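Retrosynthesis: (a) the nine O-benzyl bonds and a blocking C8–Br bond on ring D are cleared last; (b) the C3–OH and C4–H bonds of ring C go back to a C3=C4 alkene; (c) that alkene is cut by olefin metathesis; (d) O1–C2 is cut to a phenol and a cinnamyl carbonate; (e) C4–C6(D) is cut to a C6 arylmagnesium and an acetophenone.
Enabling feature: in ring C only C3 and C4 lie between the C2 stereocentre (bearing ring B) and C4a of ring A, and O1 and C4 are ortho neighbours on ring A. A vinyl group on C2 and a methylene on the C4 carbon that already carries ring D are therefore held within reach, and joining them as C3=C4 closes the pyran.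
Forward order: rings D, E and F arrive intact from (+)-gallocatechin; ring A is joined to C6 of ring D through the future C4; ring B comes in with the O1–C2 bond; ring C closes last.
Stereochemistry: C2 and C3 of ring F come from the chiral pool; C2 of ring C is set by an iridium–phosphoramidite catalyst; C3 and C4 of ring C follow from one syn hydroboration on the face opposite ring B.

Key step: step 12

Conventions: upper unit = rings A (benzo), B (catechol), C (pyran); lower unit = rings D (benzo), E (pyrogallol), F (pyran). Bn = benzyl. GC6 = (2R,3S)-3,5,7-tris(benzyloxy)-8-bromo-2-[3,4,5-tris(benzyloxy)phenyl]chroman-6-yl.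
Remark on descriptors: the carbon that becomes C2 of ring C is S in the metathesis precursor and in the chromene, where ring B outranks a vinyl or sp2 C3. It is R in the flavan-3-ol and the target, where the oxygenated C3 outranks ring B. The spatial arrangement is the same throughout.
Assumption: the (Sa,S,S) enantiomer of the phosphoramidite ligand is taken to deliver the S ether, by analogy with the parent cinnamyl carbonate and phenoxide pair; should the sense be the reverse, the mirror-image ligand is used and nothing else in the route changes.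

Step 1
Reactants: 1 (+)-gallocatechin
Product: 2 (2R,3S)-5,7-bis(benzyloxy)-2-[3,4,5-tris(benzyloxy)phenyl]chroman-3-ol
Conditions: BnBr (5.5 equiv), K2CO3, DMF, argon, 0 °C to rt
Reagents that add atoms: benzyl bromide, BrCc1ccccc1
Why: Williamson ether synthesis in which K2CO3 ionises only the five phenols, so the secondary 3-OH stays free and C2 and C3 of ring F are carried through unchanged.

Step 2
Reactants: 2 (2R,3S)-5,7-bis(benzyloxy)-2-[3,4,5-tris(benzyloxy)phenyl]chroman-3-ol
Product: 3 (2R,3S)-3,5,7-tris(benzyloxy)-2-[3,4,5-tris(benzyloxy)phenyl]chroman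
Conditions: NaH, BnBr, DMF, 0 °C to rt
Reagents that add atoms: benzyl bromide, BrCc1ccccc1
Why: Williamson ether synthesis on the sodium alkoxide of the 3-OH, safe for C2 because no free phenol is left to open ring F through a quinone methide.

Step 3
Reactants: 3 (2R,3S)-3,5,7-tris(benzyloxy)-2-[3,4,5-tris(benzyloxy)phenyl]chroman
Product: 4 (2R,3S)-3,5,7-tris(benzyloxy)-8-bromo-2-[3,4,5-tris(benzyloxy)phenyl]chroman
Conditions: NBS (1.0 equiv), CH2Cl2, −78 °C to 0 °C
Reagents that add atoms: N-bromosuccinimide, O=C1CCC(=O)N1Br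
Why: Electrophilic aromatic bromination, which in O-benzylated flavan-3-ols goes first to C8 of the phloroglucinol-type ring D, so one equivalent at low temperature should block C8 and leave C6 as the only free position of that ring.

Step 4
Reactants: 4 (2R,3S)-3,5,7-tris(benzyloxy)-8-bromo-2-[3,4,5-tris(benzyloxy)phenyl]chroman
Product: 5 (2R,3S)-3,5,7-tris(benzyloxy)-8-bromo-6-iodo-2-[3,4,5-tris(benzyloxy)phenyl]chroman
Conditions: N-iodosuccinimide (1.1 equiv), CF3CO2H (cat.), CH2Cl2–MeCN, 0 °C to rt, dark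
Reagents that add atoms: N-iodosuccinimide, O=C1CCC(=O)N1I
Why: Electrophilic aromatic iodination at C6, which is activated by the ortho 5-O and 7-O and the para O1 and should therefore react ahead of the less activated C2' and C6' positions of ring E.

Step 5
Reactants: 6 4'-(benzyloxy)-2'-hydroxyacetophenone
Product: 7 2'-(allyloxy)-4'-(benzyloxy)acetophenone
Conditions: allyl bromide, K2CO3, DMF, 60 °C
Reagents that add atoms: allyl bromide, C=CCBr
Why: Williamson ether synthesis, warmed to overcome the hydrogen bond to the ketone, that masks the phenol with a group removable later under neutral conditions.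

Step 6
Reactants: 5 (2R,3S)-3,5,7-tris(benzyloxy)-8-bromo-6-iodo-2-[3,4,5-tris(benzyloxy)phenyl]chroman; 7 2'-(allyloxy)-4'-(benzyloxy)acetophenone
Product: 10 1-[2-(allyloxy)-4-(benzyloxy)phenyl]-1-(GC6)ethene, via arylmagnesium chloride 8 (not isolated), via tertiary carbinol 9 (not isolated)
Conditions: 5, iPrMgCl·LiCl (1.1 equiv), THF, −20 to 0 °C; then 7 premixed with LaCl3·2LiCl (1.0 equiv), THF, 0 °C to rt; then 2 M aq HCl, rt
Reagents that add atoms: isopropylmagnesium chloride–lithium chloride, CC(C)[Mg]Cl.[Li+].[Cl-] (magnesium and chlorine, held only in 8)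
Why: Iodine–magnesium exchange takes the carbon–iodine bond far faster than the carbon–bromine bond, the LaCl3-promoted Grignard addition favours 1,2-addition over enolisation of the methyl ketone, and the doubly benzylic electron-rich carbinol loses water by E1 elimination in the acidic quench, which also erases its uncontrolled stereocentre.

Step 7
Reactants: 10 1-[2-(allyloxy)-4-(benzyloxy)phenyl]-1-(GC6)ethene
Product: 11 5-(benzyloxy)-2-[1-(GC6)vinyl]phenol
Conditions: Pd(PPh3)4 (5 mol %), morpholine (5 equiv), THF, rt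
Reagents that add atoms: none
Why: Tsuji–Trost deallylation, in which zerovalent palladium ionises the allyl aryl ether and morpholine captures the allyl fragment, while the crowded electron-rich aryl bromide should not undergo oxidative addition at room temperature.

Step 8
Reactants: 12 3,4-bis(benzyloxy)benzaldehyde
Product: 13 ethyl (E)-3-[3,4-bis(benzyloxy)phenyl]acrylate
Conditions: Ph3P=CHCO2Et, toluene, 80 °C
Reagents that add atoms: ethyl (triphenylphosphoranylidene)acetate, CCOC(=O)C=P(c1ccccc1)(c1ccccc1)c1ccccc1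
Why: Wittig olefination with a stabilised ylide, which gives the E cinnamate from an aromatic aldehyde.

Step 9
Reactants: 13 ethyl (E)-3-[3,4-bis(benzyloxy)phenyl]acrylate
Product: 14 (E)-3-[3,4-bis(benzyloxy)phenyl]prop-2-en-1-ol
Conditions: iBu2AlH (2.5 equiv), CH2Cl2, −78 to 0 °C; aq potassium sodium tartrate
Reagents that add atoms: none
Why: 1,2-Reduction of the conjugated ester with iBu2AlH, which leaves the E alkene and the benzyl ethers untouched.

Step 10
Reactants: 14 (E)-3-[3,4-bis(benzyloxy)phenyl]prop-2-en-1-ol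
Product: 15 (E)-3-[3,4-bis(benzyloxy)phenyl]allyl methyl carbonate
Conditions: ClCO2Me, pyridine, CH2Cl2, 0 °C
Reagents that add atoms: methyl chloroformate, COC(=O)Cl
Why: Acylation of the primary allylic alcohol to the methyl carbonate, the leaving group that also supplies methoxide as base in the next step.

Step 11
Reactants: 11 5-(benzyloxy)-2-[1-(GC6)vinyl]phenol; 15 (E)-3-[3,4-bis(benzyloxy)phenyl]allyl methyl carbonate
Product: 16 1-(GC6)-1-[4-(benzyloxy)-2-{(1S)-1-[3,4-bis(benzyloxy)phenyl]allyloxy}phenyl]ethene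
Conditions: [Ir(cod)Cl]2 (2 mol %), (Sa,S,S)-O,O'-(1,1'-binaphthalene-2,2'-diyl) N,N-bis(1-phenylethyl)phosphoramidite (4 mol %), n-PrNH2, THF, 50 °C, then evaporation; 11, 15 (1.5 equiv), K3PO4 (1.0 equiv), THF, rt to 40 °C
Reagents that add atoms: none
Why: Iridium-catalysed asymmetric allylic etherification, in which the cyclometallated iridium–phosphoramidite complex ionises 15 to a π-allyl complex and the phenoxide of 11, a member of the known 2-vinylphenol class of nucleophiles, attacks the aryl-bearing terminus anti to the metal, so the ligand alone sets the new O–CH centre as S irrespective of the remote ring F centres and the minor epimer is a diastereomer removable by chromatography.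

Step 12
Reactants: 16 1-(GC6)-1-[4-(benzyloxy)-2-{(1S)-1-[3,4-bis(benzyloxy)phenyl]allyloxy}phenyl]ethene
Product: 17 (2S)-7-(benzyloxy)-2-[3,4-bis(benzyloxy)phenyl]-4-(GC6)-2H-chromene
Conditions: second-generation Hoveyda–Grubbs catalyst RuCl2(SIMes)(=CH-C6H4-2-OiPr) (10 mol %, two portions), 1,4-benzoquinone (20 mol %), toluene (2 mM), 80 °C, argon sparge
Reagents that add atoms: none
Why: Ring-closing olefin metathesis by the Chauvin mechanism: the catalyst exchanges its alkylidene at the monosubstituted vinyl group on C2, the new alkylidene carbon (future C3) adds across the 1,1-diarylethylene with ruthenium on the CH2 terminus, and cycloreversion of the ruthenacyclobutane gives the C3=C4 bond and Ru=CH2, which leaves as ethylene in the next turnover. The closest known reaction types are the metathesis closure of 2-(1-arylvinyl)phenyl allyl ethers to 4-aryl-2H-chromenes and of 2-vinylphenyl 1-arylallyl ethers to 2-aryl-2H-chromenes. Ring C closes as a six-membered ring with both alkene carbons endocyclic, the two olefins being held ortho to each other on ring A through O1 and C4. No stereocentre is formed, and C2 is a spectator whose C–O and C–H bonds are not touched. The step needs cyclisation to win over dimerisation and over ruthenium hydride migration of the allylic double bond. The diarylethylene cannot homodimerise, any dimer formed through the vinyl groups stays metathesis-active and re-enters the cycle, high dilution with ethylene removal favours closure, and 1,4-benzoquinone suppresses hydride isomerisation.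

Step 13
Reactants: 17 (2S)-7-(benzyloxy)-2-[3,4-bis(benzyloxy)phenyl]-4-(GC6)-2H-chromene
Product: 19 (2R,3S,4S)-7-(benzyloxy)-2-[3,4-bis(benzyloxy)phenyl]-4-(GC6)chroman-3-ol, via C3 alkylborane 18 (not isolated)
Conditions: BH3·THF (5 equiv), THF, 0 °C to rt; then 3 M aq NaOH, 30% H2O2, 0 °C to rt
Reagents that add atoms: borane–tetrahydrofuran, B.C1CCOC1 (boron, held only in 18); hydrogen peroxide, OO
Why: Hydroboration–oxidation, precedented on 2-aryl-2H-chromenes, in which boron goes to C3 (the less substituted carbon, remote from the cation-stabilising aryl groups), boron and hydrogen add syn on the face opposite ring B, and oxidation with retention places the 3-OH trans to ring B and the C4 hydrogen cis to that OH, which sets C3 as S and C4 as S (2,3-trans-3,4-trans).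

Step 14
Reactants: 19 (2R,3S,4S)-7-(benzyloxy)-2-[3,4-bis(benzyloxy)phenyl]-4-(GC6)chroman-3-ol
Product: 20 target
Conditions: H2 (1 atm), Pd(OH)2/C, THF–MeOH–H2O, rt
Reagents that add atoms: none
Why: Catalytic hydrogenolysis cleaves the nine benzyl ethers and the carbon–bromine bond in one operation, while the cyclic benzylic C2–O1 bonds, the C4–C6 bond and all five stereocentres are known to survive these mild conditions in flavan-3-ol chemistry.

Compound list
1 | (+)-gallocatechin, (2R,3S) | Oc1cc(O)c2c(c1)O[C@H](c1cc(O)c(O)c(O)c1)[C@@H](O)C2 | starting material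
2 | (2R,3S)-5,7-bis(benzyloxy)-2-[3,4,5-tris(benzyloxy)phenyl]chroman-3-ol | c1c(OCc9ccccc9)cc2c(c1OCc9ccccc9)C[C@H](O)[C@@H](c3cc(OCc9ccccc9)c(OCc9ccccc9)c(OCc9ccccc9)c3)O2 | intermediate
3 | (2R,3S)-3,5,7-tris(benzyloxy)-2-[3,4,5-tris(benzyloxy)phenyl]chroman | c1c(OCc9ccccc9)cc2c(c1OCc9ccccc9)C[C@H](OCc9ccccc9)[C@@H](c3cc(OCc9ccccc9)c(OCc9ccccc9)c(OCc9ccccc9)c3)O2 | intermediate
4 | (2R,3S)-3,5,7-tris(benzyloxy)-8-bromo-2-[3,4,5-tris(benzyloxy)phenyl]chroman | c1c(OCc9ccccc9)c(Br)c2c(c1OCc9ccccc9)C[C@H](OCc9ccccc9)[C@@H](c3cc(OCc9ccccc9)c(OCc9ccccc9)c(OCc9ccccc9)c3)O2 | intermediate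
5 | (2R,3S)-3,5,7-tris(benzyloxy)-8-bromo-6-iodo-2-[3,4,5-tris(benzyloxy)phenyl]chroman | Ic1c(OCc9ccccc9)c(Br)c2c(c1OCc9ccccc9)C[C@H](OCc9ccccc9)[C@@H](c3cc(OCc9ccccc9)c(OCc9ccccc9)c(OCc9ccccc9)c3)O2 | intermediate
6 | 4'-(benzyloxy)-2'-hydroxyacetophenone | CC(=O)c1ccc(OCc2ccccc2)cc1O | starting material
7 | 2'-(allyloxy)-4'-(benzyloxy)acetophenone | CC(=O)c1ccc(OCc2ccccc2)cc1OCC=C | intermediate
8 | (GC6)magnesium chloride (not isolated) | Cl[Mg]c1c(OCc9ccccc9)c(Br)c2c(c1OCc9ccccc9)C[C@H](OCc9ccccc9)[C@@H](c3cc(OCc9ccccc9)c(OCc9ccccc9)c(OCc9ccccc9)c3)O2 | intermediate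
9 | 1-[2-(allyloxy)-4-(benzyloxy)phenyl]-1-(GC6)ethanol, both epimers at the carbinol carbon (not isolated) | CC(O)(c4ccc(OCc9ccccc9)cc4OCC=C)c1c(OCc9ccccc9)c(Br)c2c(c1OCc9ccccc9)C[C@H](OCc9ccccc9)[C@@H](c3cc(OCc9ccccc9)c(OCc9ccccc9)c(OCc9ccccc9)c3)O2 | intermediate
10 | 1-[2-(allyloxy)-4-(benzyloxy)phenyl]-1-(GC6)ethene | C=C(c4ccc(OCc9ccccc9)cc4OCC=C)c1c(OCc9ccccc9)c(Br)c2c(c1OCc9ccccc9)C[C@H](OCc9ccccc9)[C@@H](c3cc(OCc9ccccc9)c(OCc9ccccc9)c(OCc9ccccc9)c3)O2 | intermediate
11 | 5-(benzyloxy)-2-[1-(GC6)vinyl]phenol | C=C(c4ccc(OCc9ccccc9)cc4O)c1c(OCc9ccccc9)c(Br)c2c(c1OCc9ccccc9)C[C@H](OCc9ccccc9)[C@@H](c3cc(OCc9ccccc9)c(OCc9ccccc9)c(OCc9ccccc9)c3)O2 | intermediate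
12 | 3,4-bis(benzyloxy)benzaldehyde | O=Cc1ccc(OCc2ccccc2)c(OCc2ccccc2)c1 | starting material
13 | ethyl (E)-3-[3,4-bis(benzyloxy)phenyl]acrylate | CCOC(=O)/C=C/c1ccc(OCc2ccccc2)c(OCc2ccccc2)c1 | intermediate
14 | (E)-3-[3,4-bis(benzyloxy)phenyl]prop-2-en-1-ol | OC/C=C/c1ccc(OCc2ccccc2)c(OCc2ccccc2)c1 | intermediate
15 | (E)-3-[3,4-bis(benzyloxy)phenyl]allyl methyl carbonate | COC(=O)OC/C=C/c1ccc(OCc2ccccc2)c(OCc2ccccc2)c1 | intermediate
16 | 1-(GC6)-1-[4-(benzyloxy)-2-{(1S)-1-[3,4-bis(benzyloxy)phenyl]allyloxy}phenyl]ethene | C=C(c4ccc(OCc9ccccc9)cc4O[C@H](c5ccc(OCc9ccccc9)c(OCc9ccccc9)c5)C=C)c1c(OCc9ccccc9)c(Br)c2c(c1OCc9ccccc9)C[C@H](OCc9ccccc9)[C@@H](c3cc(OCc9ccccc9)c(OCc9ccccc9)c(OCc9ccccc9)c3)O2 | intermediate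
17 | (2S)-7-(benzyloxy)-2-[3,4-bis(benzyloxy)phenyl]-4-(GC6)-2H-chromene | c9ccccc9COc4ccc6c(c4)O[C@H](c5ccc(OCc9ccccc9)c(OCc9ccccc9)c5)C=C6c1c(OCc9ccccc9)c(Br)c2c(c1OCc9ccccc9)C[C@H](OCc9ccccc9)[C@@H](c3cc(OCc9ccccc9)c(OCc9ccccc9)c(OCc9ccccc9)c3)O2 | intermediate
18 | 7-(benzyloxy)-2-[3,4-bis(benzyloxy)phenyl]-3-boranyl-4-(GC6)chroman, BH2 trans to ring B and trans to ring D (not isolated) | c9ccccc9COc4ccc6c(c4)O[C@H](c5ccc(OCc9ccccc9)c(OCc9ccccc9)c5)[C@@H](B)[C@@H]6c1c(OCc9ccccc9)c(Br)c2c(c1OCc9ccccc9)C[C@H](OCc9ccccc9)[C@@H](c3cc(OCc9ccccc9)c(OCc9ccccc9)c(OCc9ccccc9)c3)O2 | intermediate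
19 | (2R,3S,4S)-7-(benzyloxy)-2-[3,4-bis(benzyloxy)phenyl]-4-(GC6)chroman-3-ol | c9ccccc9COc4ccc6c(c4)O[C@H](c5ccc(OCc9ccccc9)c(OCc9ccccc9)c5)[C@@H](O)[C@@H]6c1c(OCc9ccccc9)c(Br)c2c(c1OCc9ccccc9)C[C@H](OCc9ccccc9)[C@@H](c3cc(OCc9ccccc9)c(OCc9ccccc9)c(OCc9ccccc9)c3)O2 | intermediate
20 | target; upper unit (2R,3S,4S), lower unit (2R,3S) | Oc1ccc2c(c1)O[C@H](c1ccc(O)c(O)c1)[C@@H](O)[C@@H]2c1c(O)cc2c(c1O)C[C@H](O)[C@@H](c1cc(O)c(O)c(O)c1)O2 | target

Total step count: 14. Longest linear sequence: 10 steps (steps 1, 2, 3, 4, 6, 7, 11, 12, 13, 14).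

Steps most likely to fail

Step 12. The alkylidene generated at the vinyl group may not add to the 1,1-diarylethylene, which is shielded by the two ortho benzyloxy groups of ring D. Intermolecular metathesis at the vinyl groups, catalyst decay and migration of the allylic double bond would then consume the substrate.

The fallback keeps the metathesis closure of C3=C4 but runs it on an unhindered styrene and attaches ring D afterwards by flavan-4-yl cation chemistry. It sets out from carbonate 15 and bromide 4 and comes back to the route at 19.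
- Commercial 4-(benzyloxy)-2-hydroxybenzaldehyde is methylenated (MePPh3Br, KOtBu, THF) to 5-(benzyloxy)-2-vinylphenol F1.
- The iridium-catalysed etherification of step 11 with 15 gives 4-(benzyloxy)-2-{(1S)-1-[3,4-bis(benzyloxy)phenyl]allyloxy}-1-vinylbenzene F2.
- The second-generation Grubbs catalyst RuCl2(SIMes)(PCy3)(=CHPh) in CH2Cl2 at 40 °C closes it to (2S)-7-(benzyloxy)-2-[3,4-bis(benzyloxy)phenyl]-2H-chromene F3.
- OsO4 (cat.) with N-methylmorpholine N-oxide dihydroxylates the face opposite ring B to give (2R,3S,4S)-7-(benzyloxy)-2-[3,4-bis(benzyloxy)phenyl]chroman-3,4-diol F4.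
- BF3·OEt2 in CH2Cl2 at low temperature ionises the benzylic 4-OH. The cation is captured by C6 of 4, the only free position of ring D, on the side trans to the 3-OH, which gives 19.

Step 13. Three things may go wrong here.
- Hydroboration may be slow at the crowded trisubstituted alkene.
- Discrimination between the two faces by ring B may be incomplete.
- The C3 borane may undergo β-elimination with opening of the O1–C2 bond before it is oxidised.

Step 11. Attack of the crowded phenoxide on the π-allyl complex may be slow. Re-ionisation of the electron-rich branched ether would then lead to leakage to the linear ether and erosion of configuration at the new centre.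

The fallback changes the order of fragment union, so that the etherification is run on a small, cheap phenol used in excess and ring D is brought in afterwards. The price is a less nucleophilic, ketone-conjugated phenoxide. It sets out from 6, 15 and 5 and comes back at 16, and it makes steps 5 and 7 unnecessary.
- Phenol 6 and 15 under the conditions of step 11 give 1-[4-(benzyloxy)-2-{(1S)-1-[3,4-bis(benzyloxy)phenyl]allyloxy}phenyl]ethanone F5.
- The arylmagnesium chloride 8, made from 5 as in step 6, adds to F5 in the presence of LaCl3·2LiCl to give 1-[4-(benzyloxy)-2-{(1S)-1-[3,4-bis(benzyloxy)phenyl]allyloxy}phenyl]-1-(GC6)ethanol F6.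
- Catalytic pyridinium p-toluenesulfonate in CH2Cl2 at rt dehydrates this far more ionisable tertiary carbinol to 16 without touching the allylic ether.

Further compounds
F1 | step 12 | 5-(benzyloxy)-2-vinylphenol | C=Cc1ccc(OCc2ccccc2)cc1O
F2 | step 12 | 4-(benzyloxy)-2-{(1S)-1-[3,4-bis(benzyloxy)phenyl]allyloxy}-1-vinylbenzene | C=Cc1ccc(OCc2ccccc2)cc1O[C@H](c1ccc(OCc2ccccc2)c(OCc2ccccc2)c1)C=C
F3 | step 12 | (2S)-7-(benzyloxy)-2-[3,4-bis(benzyloxy)phenyl]-2H-chromene | c1ccccc1COc1ccc2c(c1)O[C@H](c1ccc(OCc3ccccc3)c(OCc3ccccc3)c1)C=C2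
F4 | step 12 | (2R,3S,4S)-7-(benzyloxy)-2-[3,4-bis(benzyloxy)phenyl]chroman-3,4-diol | c1ccccc1COc1ccc2c(c1)O[C@H](c1ccc(OCc3ccccc3)c(OCc3ccccc3)c1)[C@@H](O)[C@H]2O
F5 | step 11 | 1-[4-(benzyloxy)-2-{(1S)-1-[3,4-bis(benzyloxy)phenyl]allyloxy}phenyl]ethanone | CC(=O)c1ccc(OCc2ccccc2)cc1O[C@H](c1ccc(OCc2ccccc2)c(OCc2ccccc2)c1)C=C
F6 | step 11 | 1-[4-(benzyloxy)-2-{(1S)-1-[3,4-bis(benzyloxy)phenyl]allyloxy}phenyl]-1-(GC6)ethanol, both epimers at the carbinol carbon | CC(O)(c4ccc(OCc9ccccc9)cc4O[C@H](c5ccc(OCc9ccccc9)c(OCc9ccccc9)c5)C=C)c1c(OCc9ccccc9)c(Br)c2c(c1OCc9ccccc9)C[C@H](OCc9ccccc9)[C@@H](c3cc(OCc9ccccc9)c(OCc9ccccc9)c(OCc9ccccc9)c3)O2
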